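**Retrosynthetic overview**
1. 14 ⇐ 13 (loss of two pivaloyl groups) ⇐ acyclic (S)-carbinol 10, ring A–O1–C2H2–C3H(OH)–C4H2–ring B, in which ring B still sits on C4. Rings A and B are bought and ring C is formed last.
2. Key disconnection C4–C4a: activating the C3 hydroxyl lets ring B bridge C3 and C4 as a phenonium ion (a transient cyclopropane), and C4a of ring A opens it at C4. One operation gives the 1,2-aryl shift C4→C3 (an echo of the aryl migration that makes isoflavonoids in nature), ring C, and the C3 stereocentre by inversion.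
3. Enabling feature: C1' of ring B is para to the 4'-OMe and ortho to the 2'-oxygen, so it is a strong ipso nucleophile. C4a of ring A is the only free carbon ortho to O1 (C8 bears OMe) and is para to the 7-OMe. O1 and 6-OH are para, so ring A is a monoether of the symmetric 2,3-dimethoxyhydroquinone.
4. 10 ⇐ catalytic enantioselective opening of racemic epoxide 6 (ring B part) by phenol 9 (ring A part).
5. 6 and 9 both ⇐ 2,3-dimethoxyphenol 1: O-allylation, Claisen rearrangement, acylation and epoxidation for 6; oxidation to the quinone, reduction and monoacylation for 9.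

Key step: step 9

Assumption: C3 of the target is (S) (C2 > C1' > C4 > H), and the (R,R)-cobalt–salen complex is taken to consume the (S)-enantiomer of 6, as it does with other alkyl-substituted terminal epoxides.

Step 1
Reactants: 1 2,3-dimethoxyphenol; 2 allyl bromide
Product: 3 1-(allyloxy)-2,3-dimethoxybenzene
Conditions: K2CO3, acetone, reflux
Reagents that add atoms: none
Why: Williamson ether synthesis, a standard SN2 O-alkylation of a phenoxide by a primary allylic bromide.

Step 2
Reactants: 3 1-(allyloxy)-2,3-dimethoxybenzene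
Product: 4 6-allyl-2,3-dimethoxyphenol
Conditions: N,N-diethylaniline, 200 °C
Reagents that add atoms: none
Why: Aromatic Claisen rearrangement; the [3,3] shift can end only at C6 because the other ortho carbon bears OMe, and tautomerisation restores the phenol that becomes the 2'-OH.

Step 3
Reactants: 4 6-allyl-2,3-dimethoxyphenol
Product: 5 6-allyl-2,3-dimethoxyphenyl pivalate
Conditions: PivCl, Et3N, DMAP (cat.), CH2Cl2, 0 °C to rt
Reagents that add atoms: pivaloyl chloride, CC(C)(C)C(=O)Cl
Why: DMAP-catalysed O-acylation of a phenol; the acyl group makes the 2'-oxygen non-nucleophilic for step 9.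

Step 4
Reactants: 5 6-allyl-2,3-dimethoxyphenyl pivalate
Product: 6 rac-2,3-dimethoxy-6-(oxiran-2-ylmethyl)phenyl pivalate
Conditions: mCPBA, CH2Cl2, 0 °C to rt
Reagents that add atoms: mCPBA, OOC(=O)c1cccc(Cl)c1
Why: Prilezhaev epoxidation of the only alkene; the aryl ester and aryl ethers are inert to the peracid, and the racemate is wanted for step 8.

Step 5
Reactants: 1 2,3-dimethoxyphenol
Product: 7 2,3-dimethoxy-1,4-benzoquinone
Conditions: (KSO3)2NO (2.5 equiv), KH2PO4 buffer, H2O/acetone, rt
Reagents that add atoms: potassium nitrosodisulfonate, [K+].[K+].[O]N(S(=O)(=O)[O-])S(=O)(=O)[O-]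
Why: Teuber oxidation; two equivalents of the nitroxyl radical salt turn a phenol with a free para position into the para-quinone, the new oxygen coming from the reagent.

Step 6
Reactants: 7 2,3-dimethoxy-1,4-benzoquinone
Product: 8 2,3-dimethoxybenzene-1,4-diol
Conditions: Na2S2O4, H2O/EtOAc, rt, argon
Reagents that add atoms: none
Why: Dithionite reduction of a quinone to its hydroquinone, a fast two-electron, two-proton transfer that touches nothing else.

Step 7
Reactants: 8 2,3-dimethoxybenzene-1,4-diol
Product: 9 4-hydroxy-2,3-dimethoxyphenyl pivalate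
Conditions: PivCl (0.95 equiv, slow addition), pyridine, CH2Cl2, −20 °C
Reagents that add atoms: pivaloyl chloride, CC(C)(C)C(=O)Cl
Why: Monoacylation of a symmetric hydroquinone with a bulky acyl chloride; the two hydroxyls are equivalent, so only one monoester can form, and diester and unreacted 8 are separable.

Step 8
Reactants: 6 rac-2,3-dimethoxy-6-(oxiran-2-ylmethyl)phenyl pivalate; 9 4-hydroxy-2,3-dimethoxyphenyl pivalate
Product: 10 (S)-1-[2,3-dimethoxy-4-(pivaloyloxy)phenoxy]-3-[3,4-dimethoxy-2-(pivaloyloxy)phenyl]propan-2-ol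
Conditions: (R,R)-(salen)Co(OC(CF3)3) (5 mol %; salen = N,N'-bis(3,5-di-tert-butylsalicylidene)-1,2-cyclohexanediaminate), 6 (2.2 equiv), 9 (1 equiv), 3 Å MS, t-BuOMe, 4 °C to rt
Reagents that add atoms: none
Why: Cobalt–salen catalysed phenolic kinetic resolution of a terminal epoxide; the chiral trivalent cobalt complex activates only the (S)-epoxide for attack of 9 at the terminal CH2, so the carbinol centre of 10 is the untouched epoxide carbon selected by the catalyst.

Step 9
Reactants: 10 (S)-1-[2,3-dimethoxy-4-(pivaloyloxy)phenoxy]-3-[3,4-dimethoxy-2-(pivaloyloxy)phenyl]propan-2-ol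
Product: 13 (3S)-3-[3,4-dimethoxy-2-(pivaloyloxy)phenyl]-7,8-dimethoxychroman-6-yl pivalate, via secondary triflate 11 (not isolated), via phenonium triflate 12 (not isolated)
Conditions: Tf2O (1.1 equiv), 2,6-di-tert-butyl-4-methylpyridine (3 equiv), CH2Cl2 (0.01 M), −78 °C; then HFIP (20 vol %) at −20 °C, to rt
Reagents that add atoms: triflic anhydride, O=S(=O)(OS(=O)(=O)C(F)(F)F)C(F)(F)F (its triflyl group is carried by 11 and 12 only and is lost again before 13)
Why: Proposed new method: the secondary triflate 11 should ionise with anchimeric assistance of ring B, C1' attacking C3 from the back in a 3-exo-tet closure (Ar1-3 participation) to give the spiro-cyclopropane phenonium ion 12, after which C4a of ring A should open 12 at its CH2 carbon C4 in a Friedel–Crafts alkylation and loss of the C4a proton to the pyridine base restores ring A. The closest known reaction types are the Friedel–Crafts capture of phenonium ions from β-aryl alcohols, sulfonates and epoxides by external arenes in HFIP, and the 6-endo epoxide–arene cyclisation of aryl glycidyl ethers to chroman-3-ols, which has the same O–CH2 tether and the same choice between the two carbons of a three-membered ring; what is new is the union of aryl shift and ring closure on an aryl ether. Ring C closes in the 6-endo-tet sense with respect to the three-membered ring (Ar2-6 mode), and the transient cyclopropane is opened again in the same event. The only stereocentre, C3, is controlled by the carbinol configuration of 10: the C3–O bond is replaced by the C3–C1' bond with inversion and C3 is not touched afterwards, so (S)-10 maps onto (3S)-13. Three selectivities are needed: carbon rather than oxygen participation of ring B, secured by the pivaloyl group on the 2'-oxygen; attack at C4 rather than C3, secured by the six- versus five-membered transition state, the primary nature of C4 and the inductive deactivation of C3 by its CH2OAr substituent; and a single site on ring A, secured because C8 bears OMe so that C4a is the only free carbon ortho to O1. High dilution and a hindered non-nucleophilic base should hold back intermolecular alkylation and elimination.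

Step 10
Reactants: 13 (3S)-3-[3,4-dimethoxy-2-(pivaloyloxy)phenyl]-7,8-dimethoxychroman-6-yl pivalate
Product: 14 (3S)-3-(2-hydroxy-3,4-dimethoxyphenyl)-7,8-dimethoxychroman-6-ol (CNP0416342.1)
Conditions: LiAlH4 (3 equiv), THF, 0 °C, argon; then 1 M HCl
Reagents that add atoms: none
Why: Hydride reduction of both hindered aryl esters frees 6-OH and 2'-OH without exposing the electron-rich phenols to base and air, and C3 has no pathway for epimerisation.

**Compound list**
1 | 2,3-dimethoxyphenol | COc1cccc(O)c1OC | starting material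
2 | allyl bromide | C=CCBr | starting material
3 | 1-(allyloxy)-2,3-dimethoxybenzene | C=CCOc1cccc(OC)c1OC | intermediate
4 | 6-allyl-2,3-dimethoxyphenol | C=CCc1ccc(OC)c(OC)c1O | intermediate
5 | 6-allyl-2,3-dimethoxyphenyl pivalate | C=CCc1ccc(OC)c(OC)c1OC(=O)C(C)(C)C | intermediate
6 | rac-2,3-dimethoxy-6-(oxiran-2-ylmethyl)phenyl pivalate | COc1ccc(CC2CO2)c(OC(=O)C(C)(C)C)c1OC | intermediate
7 | 2,3-dimethoxy-1,4-benzoquinone | COC1=C(OC)C(=O)C=CC1=O | intermediate
8 | 2,3-dimethoxybenzene-1,4-diol | COc1c(O)ccc(O)c1OC | intermediate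
9 | 4-hydroxy-2,3-dimethoxyphenyl pivalate | COc1c(O)ccc(OC(=O)C(C)(C)C)c1OC | intermediate
10 | (S)-1-[2,3-dimethoxy-4-(pivaloyloxy)phenoxy]-3-[3,4-dimethoxy-2-(pivaloyloxy)phenyl]propan-2-ol | COc1ccc(C[C@H](O)COc2ccc(OC(=O)C(C)(C)C)c(OC)c2OC)c(OC(=O)C(C)(C)C)c1OC | intermediate
11 | (S)-triflate of 10 (not isolated) | COc1ccc(C[C@H](OS(=O)(=O)C(F)(F)F)COc2ccc(OC(=O)C(C)(C)C)c(OC)c2OC)c(OC(=O)C(C)(C)C)c1OC | intermediate
12 | phenonium triflate: ring B spiro-fused at C1' to the C3–C4 cyclopropane, drawn as its 4'-oxocarbenium form, spiro carbon left undefined (not isolated) | C[O+]=C1C=CC2(C[C@@H]2COc3ccc(OC(=O)C(C)(C)C)c(OC)c3OC)C(OC(=O)C(C)(C)C)=C1OC.[O-]S(=O)(=O)C(F)(F)F | intermediate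
13 | (3S)-3-[3,4-dimethoxy-2-(pivaloyloxy)phenyl]-7,8-dimethoxychroman-6-yl pivalate | COc1ccc([C@H]2COc3c(cc(OC(=O)C(C)(C)C)c(OC)c3OC)C2)c(OC(=O)C(C)(C)C)c1OC | intermediate
14 | (3S)-3-(2-hydroxy-3,4-dimethoxyphenyl)-7,8-dimethoxychroman-6-ol | COc1ccc([C@H]2COc3c(cc(O)c(OC)c3OC)C2)c(O)c1OC | target

**Step count and risks**
Total steps: 10. Longest linear sequence: 7 (steps 1, 2, 3, 4, 8, 9, 10).

1. Step 9 (bears the label).
- What may go wrong: opening of the bridged ion at C3 with five-ring closure; a 1,2-hydride shift from C4 to C3 followed by closure to the 4-aryl skeleton; elimination of triflic acid; or intermolecular alkylation.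
- Fallback, known chemistry only, sets out from 9 (and from 1 for ring B) and comes back at 14. The aryl shift is given up, the same C4–C4a bond is closed on an epoxide instead of on the bridged ion, and C3 is set by hydrogenation.
- Phenol 9 is alkylated with epichlorohydrin (K2CO3, DMF) to the racemic glycidyl ether F1. The established 6-endo epoxide–arene Friedel–Crafts cyclisation (HFIP, 60 °C) should give the chroman-3-ol F2. Dess–Martin oxidation gives the chroman-3-one F3, and KN(SiMe3)2/PhNTf2 (THF, −78 °C) its conjugated enol triflate F4.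
- In parallel, 1 is turned into its MOM ether F5 (MOMCl, iPr2NEt). Directed ortho-lithiation next to the OMOM group (n-BuLi, THF, 0 °C) and B(OMe)3 then give the boronic acid F6.
- Suzuki–Miyaura coupling of F4 with F6 (Pd(PPh3)4, K3PO4, dioxane, 80 °C) should give the isoflav-3-ene F7. Asymmetric hydrogenation with [Ir(cod)(tBu-PHOX)]B[3,5-(CF3)2C6H3]4 (ligand antipode chosen for the 3S sense, H2, CH2Cl2) should give the (S)-isoflavan F8.
- HCl/MeOH removes the MOM group to give the 6-O-pivalate F9, which under the conditions of step 10 gives 14.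

2. Step 8.
- What may go wrong: slow or unselective opening, because the phenol is ortho-substituted and electron-rich and may reduce the trivalent cobalt to inactive divalent cobalt.
- Fallback sets out from 6 and comes back at 10; resolution and C–O bond formation are separated.
- Hydrolytic kinetic resolution of 6 with (S,S)-(salen)Co(OAc) and water (0.55 equiv) should hydrolyse the (R)-epoxide and leave the (S)-epoxide F10.
- F10 is separated and then opened at its terminal carbon by phenol 9 in a plain SN2 reaction (CsF, DMF, 60 °C) to give 10.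

3. Step 7.
- What may go wrong: over-acylation for lack of discrimination between the two equivalent hydroxyls, and air oxidation of the hydroquinone during handling.
- Fallback sets out from 1 and comes back at 9, replacing steps 5 to 7; the two oxygens are differentiated from the moment the second one is introduced.
- Elbs persulfate oxidation of 1 (K2S2O8, aq. KOH, 0 °C to rt) should give the para-hydroxyaryl sulfate salt F11.
- Schotten–Baumann acylation of its free phenol (PivCl, aq. KOH/CH2Cl2) gives the pivalate sulfate salt F12, and acid hydrolysis of the aryl sulfate (2 M HCl, THF, 50 °C) gives 9.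

**Further compounds**
F1 | step 9 | rac-2,3-dimethoxy-4-(oxiran-2-ylmethoxy)phenyl pivalate | COc1c(OCC2CO2)ccc(OC(=O)C(C)(C)C)c1OC
F2 | step 9 | rac-3-hydroxy-7,8-dimethoxychroman-6-yl pivalate | OC1COc2c(C1)cc(OC(=O)C(C)(C)C)c(OC)c2OC
F3 | step 9 | 7,8-dimethoxy-3-oxochroman-6-yl pivalate | O=C1COc2c(C1)cc(OC(=O)C(C)(C)C)c(OC)c2OC
F4 | step 9 | 7,8-dimethoxy-3-(triflyloxy)-2H-chromen-6-yl pivalate | FC(F)(F)S(=O)(=O)OC1=Cc2cc(OC(=O)C(C)(C)C)c(OC)c(OC)c2OC1
F5 | step 9 | 1,2-dimethoxy-3-(methoxymethoxy)benzene | COCOc1cccc(OC)c1OC
F6 | step 9 | [3,4-dimethoxy-2-(methoxymethoxy)phenyl]boronic acid | COCOc1c(B(O)O)ccc(OC)c1OC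
F7 | step 9 | 3-[3,4-dimethoxy-2-(methoxymethoxy)phenyl]-7,8-dimethoxy-2H-chromen-6-yl pivalate | COCOc1c(C2=Cc3cc(OC(=O)C(C)(C)C)c(OC)c(OC)c3OC2)ccc(OC)c1OC
F8 | step 9 | (3S)-3-[3,4-dimethoxy-2-(methoxymethoxy)phenyl]-7,8-dimethoxychroman-6-yl pivalate | COCOc1c([C@H]2COc3c(cc(OC(=O)C(C)(C)C)c(OC)c3OC)C2)ccc(OC)c1OC
F9 | step 9 | (3S)-3-(2-hydroxy-3,4-dimethoxyphenyl)-7,8-dimethoxychroman-6-yl pivalate | COc1ccc([C@H]2COc3c(cc(OC(=O)C(C)(C)C)c(OC)c3OC)C2)c(O)c1OC
F10 | step 8 | (S)-2,3-dimethoxy-6-(oxiran-2-ylmethyl)phenyl pivalate | COc1ccc(C[C@H]2CO2)c(OC(=O)C(C)(C)C)c1OC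
F11 | step 7 | potassium 4-hydroxy-2,3-dimethoxyphenyl sulfate | COc1c(O)ccc(OS(=O)(=O)[O-])c1OC.[K+]
F12 | step 7 | potassium 2,3-dimethoxy-4-(pivaloyloxy)phenyl sulfate | COc1c(OC(=O)C(C)(C)C)ccc(OS(=O)(=O)[O-])c1OC.[K+]
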